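**Assumption:** the SMILES defines the C4=C5 alkene as Z (C3 and C6 cis) and the stereocentres as 1S,6R,8S, and that isomer is made; atom labels C1–C15 follow germacrane numbering of the target.

## Retrosynthetic overview

1. Target ⇐ 1-ketone (CBS reduction sets C1) ⇐ ten-membered keto-lactone formed by ring expansion of a 6/6-fused tricyclic tertiary alcohol: vinylogous retro-aldol cleavage of the C1–C6 bond, with a 2-furanolate as leaving group.
2. Tricyclic alcohol ⇐ intramolecular Nozaki–Hiyama–Kishi addition of C10 to the C1 ketone ⇐ catalytic asymmetric 2-bromoallylation of a β-formyl spiro-butenolide (sets C8).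
3. Spiro-butenolide ⇐ alkoxide-directed anti-carbomagnesiation/carboxylation of a tertiary propargylic alcohol (C7–C8 and C11–C12 bonds, C7=C11 geometry) ⇐ acetylide addition to 6-hydroxy-3-methylcyclohex-2-enone.
4. The (4Z)-alkene is carried throughout as the ring alkene of 3-methylcyclohexenone.
5. Ring order: cyclohexene (bought) → butenolide → methylenecyclohexane → ten-membered carbocycle (by expansion).

## Route

Step 1
Reactants: 1 3-methylcyclohex-2-en-1-one
Product: 4 6-hydroxy-3-methylcyclohex-2-en-1-one (racemic), via silyl dienol ether 2 (not isolated), via silyloxy ketone 3 (not isolated)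
Conditions: LiN(i-Pr)2, Me3SiCl, THF, −78 °C; then mCPBA, hexane, −15 to 23 °C; then 1 M HCl, THF, 23 °C
Reagents that add atoms: mCPBA (3-chloroperoxybenzoic acid), O=C(OO)c1cccc(Cl)c1
Why: Kinetic deprotonation gives the cross-conjugated 2-silyloxydiene, whose electron-rich enol ether bond is epoxidised selectively and rearranges to the alpha'-oxygenated enone (Rubottom oxidation); the new carbinol is racemic, which is harmless because it becomes the C1 ketone in step 5.

Step 2
Reactants: 4 6-hydroxy-3-methylcyclohex-2-en-1-one; 5 tert-butyldimethyl(prop-2-yn-1-yloxy)silane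
Product: 7 2-{3-[(tert-butyldimethylsilyl)oxy]prop-1-yn-1-yl}-4-methylcyclohex-3-ene-1,2-diol (racemic diastereomer mixture), via lithium acetylide 6 (not isolated)
Conditions: 5 (2.3 equiv), n-BuLi (2.2 equiv), THF, −78 °C; then 4, −78 to 0 °C; H2O
Reagents that add atoms: none
Why: Lithium acetylides add 1,2 to enones (the first equivalent only deprotonates the hydroxyl), giving the tertiary propargylic alcohol at the future C6; its configuration and that of the neighbouring carbinol are irrelevant because C1 is oxidised in step 5 and C6 is planarised in step 8.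

Step 3
Reactants: 7 2-{3-[(tert-butyldimethylsilyl)oxy]prop-1-yn-1-yl}-4-methylcyclohex-3-ene-1,2-diol
Product: 10 4-{[dimethyl(propan-2-yloxy)silyl]methyl}-10-hydroxy-7-methyl-3-{[(tert-butyldimethylsilyl)oxy]methyl}-1-oxaspiro[4.5]deca-3,6-dien-2-one (racemic diastereomer mixture), via alkenylmagnesium chelate 8 (not isolated), via hydroxy acid 9 (not isolated)
Conditions: i-PrO(Me)2SiCH2MgCl (4 equiv), CuI (10 mol%), THF, 0 to 45 °C; then CO2 (1 atm), 0 °C; then 1 M HCl, 0 °C
Reagents that add atoms: [dimethyl(propan-2-yloxy)silyl]methylmagnesium chloride, CC(C)O[Si](C)(C)C[Mg]Cl; carbon dioxide, O=C=O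
Why: Copper-catalysed alkoxide-directed anti-carbomagnesiation of the propargylic alcohol (Duboudin–Fallis reaction) puts the silylmethyl group on C7 and magnesium on C11 cis to the alkoxide in a five-membered chelate, so carboxylation and acid lactonisation can only give the butenolide with the required C7=C11 geometry.

Step 4
Reactants: 10 4-{[dimethyl(propan-2-yloxy)silyl]methyl}-10-hydroxy-7-methyl-3-{[(tert-butyldimethylsilyl)oxy]methyl}-1-oxaspiro[4.5]deca-3,6-dien-2-one
Product: 11 10-hydroxy-4-(hydroxymethyl)-7-methyl-3-{[(tert-butyldimethylsilyl)oxy]methyl}-1-oxaspiro[4.5]deca-3,6-dien-2-one (racemic diastereomer mixture)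
Conditions: H2O2 (30% aq.), KF, KHCO3, THF/MeOH 1:1, 23 °C
Reagents that add atoms: hydrogen peroxide, OO
Why: Tamao–Fleming oxidation replaces the alkoxysilyl group by hydroxyl at C8, the fluoride-activated peroxide attacking silicon and not the electron-poor tetrasubstituted butenolide alkene or the ring alkene.

Step 5
Reactants: 11 10-hydroxy-4-(hydroxymethyl)-7-methyl-3-{[(tert-butyldimethylsilyl)oxy]methyl}-1-oxaspiro[4.5]deca-3,6-dien-2-one
Product: 12 7-methyl-2,10-dioxo-3-{[(tert-butyldimethylsilyl)oxy]methyl}-1-oxaspiro[4.5]deca-3,6-diene-4-carbaldehyde (racemic; spiro carbon = C6, ring ketone = C1, formyl carbon = C8)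
Conditions: Dess–Martin periodinane (2.6 equiv), CH2Cl2, 0 to 23 °C
Reagents that add atoms: none
Why: Dess–Martin oxidation converts the primary allylic alcohol into the aldehyde and the secondary alcohol into the ketone in one operation under neutral conditions that leave the silyl ether, the lactone and both alkenes untouched.

Step 6
Reactants: 12 7-methyl-2,10-dioxo-3-{[(tert-butyldimethylsilyl)oxy]methyl}-1-oxaspiro[4.5]deca-3,6-diene-4-carbaldehyde; 13 2,3-dibromoprop-1-ene
Product: 14 4-{(1S)-3-bromo-1-[(triethylsilyl)oxy]but-3-en-1-yl}-7-methyl-3-{[(tert-butyldimethylsilyl)oxy]methyl}-1-oxaspiro[4.5]deca-3,6-diene-2,10-dione (1:1 mixture of spiro epimers)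
Conditions: 13 (2 equiv), CrBr3 (10 mol%), Kishi-type chiral (4,5-dihydrooxazol-2-yl)aryl sulfonamide ligand (11 mol%), Et3N (20 mol%), CoC32H16N8 (cobalt phthalocyanine, 1 mol%), Mn powder, Et3SiCl, MeCN, 0 °C
Reagents that add atoms: chlorotriethylsilane, CC[Si](Cl)(CC)CC
Why: Catalytic asymmetric Nozaki–Hiyama–Kishi 2-haloallylation: the allylchromium reagent from 13 adds only to the aldehyde, the ligand enantiomer is chosen for Si-face attack so that C8 is S in both spiro epimers, and Et3SiCl releases the product from chromium as its triethylsilyl ether.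

Step 7
Reactants: 14 4-{(1S)-3-bromo-1-[(triethylsilyl)oxy]but-3-en-1-yl}-7-methyl-3-{[(tert-butyldimethylsilyl)oxy]methyl}-1-oxaspiro[4.5]deca-3,6-diene-2,10-dione
Product: 15 (8S)-13-[(tert-butyldimethylsilyl)oxy]-1-hydroxy-8-[(triethylsilyl)oxy]-1,6-cyclogermacra-4,7(11),10(14)-trien-6,12-olide (tricyclic, extra C1–C6 bond; diastereomer mixture at C1 and C6)
Conditions: CrCl2 (6 equiv), NiCl2 (2 mol%), DMF, 23 °C; aqueous NH4Cl
Reagents that add atoms: none
Why: Intramolecular Nozaki–Hiyama–Kishi reaction: the alkenylchromium species formed from the vinyl bromide under nickel catalysis closes a six-membered ring onto the neighbouring ketone while tolerating the lactone and silyl ethers; the configurations at C1 and C6 do not matter because both centres are reset in step 8.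

Step 8
Reactants: 15 (8S)-13-[(tert-butyldimethylsilyl)oxy]-1-hydroxy-8-[(triethylsilyl)oxy]-1,6-cyclogermacra-4,7(11),10(14)-trien-6,12-olide
Product: 18 (4Z,6R,8S)-13-[(tert-butyldimethylsilyl)oxy]-1-oxo-8-[(triethylsilyl)oxy]germacra-4,7(11),10(14)-trien-6,12-olide, via potassium alkoxide 16 (not isolated), via potassium furanolate 17 (not isolated)
Conditions: KN(SiMe3)2 (1.05 equiv), THF, −78 °C, 15 min; then AcOH (2 equiv) in THF, −78 °C
Reagents that add atoms: none
Why: Proposed new method: the tertiary potassium alkoxide should fragment by a vinylogous retro-aldol cleavage of the C1–C6 bond, which stands perpendicular to the butenolide plane and releases an aromatic 2-furanolate as the carbanion leaving group, so the 6/6 bicycle opens to the ten-membered 1-ketone (four-atom ring expansion, the ring alkene becoming the 4Z alkene); protonation at C6 anti to the bulky triethylsilyloxy group of the A(1,3)-locked C8 rotamer is expected to set 6R; the closest known reactions are base-induced retro-aldol ring expansions of bicyclic beta-hydroxy ketones and the reversible vinylogous aldol addition of 2-silyloxyfurans to ketones.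

Step 9
Reactants: 18 (4Z,6R,8S)-13-[(tert-butyldimethylsilyl)oxy]-1-oxo-8-[(triethylsilyl)oxy]germacra-4,7(11),10(14)-trien-6,12-olide
Product: 20 (4Z,6R,8S)-8,13-diacetoxy-1-oxogermacra-4,7(11),10(14)-trien-6,12-olide, via diol 19 (not isolated)
Conditions: HF·pyridine, THF/pyridine, 0 to 23 °C; then Ac2O, DMAP (cat.), 23 °C
Reagents that add atoms: acetic anhydride, CC(=O)OC(C)=O
Why: Fluoride removes both silyl ethers and the freed primary and secondary alcohols are acetylated in the same pot (DMAP-catalysed acylation), conditions mild enough for the enone and the epimerisable C6.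

Step 10
Reactants: 20 (4Z,6R,8S)-8,13-diacetoxy-1-oxogermacra-4,7(11),10(14)-trien-6,12-olide
Product: 21 (1S,4Z,6R,8S)-8,13-diacetoxy-1-hydroxygermacra-4,7(11),10(14)-trien-6,12-olide (8alpha,13-diacetoxy-1alpha-hydroxygermacra-4,7(11),10(14)-trien-6alpha,12-olide)
Conditions: (R)-2-methyl-CBS-oxazaborolidine (0.5 equiv), catecholborane (2 equiv), toluene, −78 °C; pH 7 buffer
Reagents that add atoms: none
Why: Corey–Bakshi–Shibata reduction: the (R)-oxazaborolidine binds the ketone with the alkenyl C10 side as the large group and delivers hydride 1,2 to give the (1S)-allylic alcohol, leaving the lactone, acetates and alkenes untouched at low temperature.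

## Compound list

1 | 3-methylcyclohex-2-en-1-one | CC1=CC(=O)CCC1 | starting material
2 | trimethyl[(4-methylcyclohexa-1,3-dien-2-yl)oxy]silane | CC1=CC(O[Si](C)(C)C)=CCC1 | intermediate
3 | 3-methyl-6-[(trimethylsilyl)oxy]cyclohex-2-en-1-one (racemic) | CC1=CC(=O)C(O[Si](C)(C)C)CC1 | intermediate
4 | 6-hydroxy-3-methylcyclohex-2-en-1-one (racemic) | CC1=CC(=O)C(O)CC1 | intermediate
5 | tert-butyldimethyl(prop-2-yn-1-yloxy)silane (silyl-protected propargyl alcohol) | C#CCO[Si](C)(C)C(C)(C)C | starting material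
6 | lithium acetylide of 5, {3-[(tert-butyldimethylsilyl)oxy]prop-1-yn-1-yl}lithium | [Li]C#CCO[Si](C)(C)C(C)(C)C | intermediate
7 | 2-{3-[(tert-butyldimethylsilyl)oxy]prop-1-yn-1-yl}-4-methylcyclohex-3-ene-1,2-diol (racemic, cis/trans mixture) | CC1=CC(O)(C#CCO[Si](C)(C)C(C)(C)C)C(O)CC1 | intermediate
8 | alkenylmagnesium chelate: tris(chloromagnesium) derivative of the carbomagnesiated diol, Mg on C11 cis to the tertiary alkoxide | CC1=CC(O[Mg]Cl)(/C(C[Si](C)(C)OC(C)C)=C(\[Mg]Cl)CO[Si](C)(C)C(C)(C)C)C(O[Mg]Cl)CC1 | intermediate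
9 | (2E)-2-{[(tert-butyldimethylsilyl)oxy]methyl}-3-(1,2-dihydroxy-4-methylcyclohex-3-en-1-yl)-4-[dimethyl(propan-2-yloxy)silyl]but-2-enoic acid (carboxyl cis to the tertiary carbinol) | CC1=CC(O)(/C(C[Si](C)(C)OC(C)C)=C(\C(=O)O)CO[Si](C)(C)C(C)(C)C)C(O)CC1 | intermediate
10 | 4-{[dimethyl(propan-2-yloxy)silyl]methyl}-10-hydroxy-7-methyl-3-{[(tert-butyldimethylsilyl)oxy]methyl}-1-oxaspiro[4.5]deca-3,6-dien-2-one (racemic diastereomer mixture) | CC1=CC2(OC(=O)C(CO[Si](C)(C)C(C)(C)C)=C2C[Si](C)(C)OC(C)C)C(O)CC1 | intermediate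
11 | 10-hydroxy-4-(hydroxymethyl)-7-methyl-3-{[(tert-butyldimethylsilyl)oxy]methyl}-1-oxaspiro[4.5]deca-3,6-dien-2-one (racemic diastereomer mixture) | CC1=CC2(OC(=O)C(CO[Si](C)(C)C(C)(C)C)=C2CO)C(O)CC1 | intermediate
12 | 7-methyl-2,10-dioxo-3-{[(tert-butyldimethylsilyl)oxy]methyl}-1-oxaspiro[4.5]deca-3,6-diene-4-carbaldehyde (racemic) | CC1=CC2(OC(=O)C(CO[Si](C)(C)C(C)(C)C)=C2C=O)C(=O)CC1 | intermediate
13 | 2,3-dibromoprop-1-ene | C=C(Br)CBr | starting material
14 | 4-{(1S)-3-bromo-1-[(triethylsilyl)oxy]but-3-en-1-yl}-7-methyl-3-{[(tert-butyldimethylsilyl)oxy]methyl}-1-oxaspiro[4.5]deca-3,6-diene-2,10-dione (both spiro epimers) | C=C(Br)C[C@H](O[Si](CC)(CC)CC)C1=C(CO[Si](C)(C)C(C)(C)C)C(=O)OC12C=C(C)CCC2=O | intermediate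
15 | (8S)-13-[(tert-butyldimethylsilyl)oxy]-1-hydroxy-8-[(triethylsilyl)oxy]-1,6-cyclogermacra-4,7(11),10(14)-trien-6,12-olide (tricyclic; mixture at C1 and C6) | C=C1C[C@H](O[Si](CC)(CC)CC)C2=C(CO[Si](C)(C)C(C)(C)C)C(=O)OC23C=C(C)CCC13O | intermediate
16 | potassium alkoxide of 15 | C=C1C[C@H](O[Si](CC)(CC)CC)C2=C(CO[Si](C)(C)C(C)(C)C)C(=O)OC23C=C(C)CCC13[O-].[K+] | intermediate
17 | potassium 2-furanolate of the ring-expanded ketone (furan ring = O, C12, C11, C7, C6; ten-membered 1-ketone) | C=C1C[C@H](O[Si](CC)(CC)CC)c2c(CO[Si](C)(C)C(C)(C)C)c([O-])oc2/C=C(/C)CCC1=O.[K+] | intermediate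
18 | (4Z,6R,8S)-13-[(tert-butyldimethylsilyl)oxy]-1-oxo-8-[(triethylsilyl)oxy]germacra-4,7(11),10(14)-trien-6,12-olide | C=C1C[C@H](O[Si](CC)(CC)CC)C2=C(CO[Si](C)(C)C(C)(C)C)C(=O)O[C@@H]2/C=C(/C)CCC1=O | intermediate
19 | (4Z,6R,8S)-8,13-dihydroxy-1-oxogermacra-4,7(11),10(14)-trien-6,12-olide | C=C1C[C@H](O)C2=C(CO)C(=O)O[C@@H]2/C=C(/C)CCC1=O | intermediate
20 | (4Z,6R,8S)-8,13-diacetoxy-1-oxogermacra-4,7(11),10(14)-trien-6,12-olide | C=C1C[C@H](OC(C)=O)C2=C(COC(C)=O)C(=O)O[C@@H]2/C=C(/C)CCC1=O | intermediate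
21 | (1S,4Z,6R,8S)-8,13-diacetoxy-1-hydroxygermacra-4,7(11),10(14)-trien-6,12-olide | C=C1C[C@H](OC(C)=O)C2=C(COC(C)=O)C(=O)O[C@@H]2/C=C(/C)CC[C@@H]1O | target

## Step count and risks

Total: 10 steps. Longest linear sequence: 10 steps (1 to 21; 5 and 13 enter as bought building blocks).

**Most likely to fail: step 3 (carbomagnesiation/carboxylation).** The hindered tertiary magnesium chelate 8 may carboxylate or lactonise poorly. The fallback sets out from 7 and returns at 10. The same directed carbomagnesiation is quenched with iodine instead of CO2 to isolate the vinyl iodide 2-{(2E)-4-[(tert-butyldimethylsilyl)oxy]-1-[dimethyl(propan-2-yloxy)silyl]-3-iodobut-2-en-2-yl}-4-methylcyclohex-3-ene-1,2-diol F1 (iodine cis to the tertiary carbinol). The butenolide is then closed by palladium-catalysed carbonylative lactonisation (PdCl2(PPh3)2, CO 1 atm, K2CO3, THF, 50 °C), a standard route from (Z)-gamma-hydroxy vinyl iodides to butenolides.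

**Most likely to fail: step 8 (the proposed ring expansion).** Three things can go wrong:
- the alkoxide may not fragment at low temperature;
- the furanolate 17 may add transannularly to the new alpha-methylene ketone (C6 or C11 onto C14) before it is protonated;
- protonation may give the C6 epimer.

The fallback uses known chemistry, sets out from 15 and returns at 18. Alkoxy-radical beta-scission under Suárez conditions (PhI(OAc)2, I2, cyclohexane/CH2Cl2, visible light, 23 °C) cleaves the same C1–C6 bond, because it gives the most stabilised, alpha-oxygenated and doubly allylic radical. Oxidation and acetate capture give (4Z,8S)-6-acetoxy-13-[(tert-butyldimethylsilyl)oxy]-1-oxo-8-[(triethylsilyl)oxy]germacra-4,7(11),10(14)-trien-6,12-olide F2. Zinc dust in AcOH/THF at 0 °C then removes the gamma-acetoxy group reductively through the zinc dienolate.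

**Most likely to fail: step 10 (CBS reduction).** The catalyst may be mismatched with the C6/C8 bias of the macrocycle. The fallback sets out from 20 and returns at 21. Luche reduction (NaBH4, CeCl3, MeOH, −78 °C) gives both C1 alcohols under substrate control and they are separated. The unwanted (1R,4Z,6R,8S)-8,13-diacetoxy-1-hydroxygermacra-4,7(11),10(14)-trien-6,12-olide F3 is inverted by Mitsunobu reaction with formic acid (PPh3, DIAD, THF, 0 °C) to (1S,4Z,6R,8S)-8,13-diacetoxy-1-(formyloxy)germacra-4,7(11),10(14)-trien-6,12-olide F4. The formate is then removed selectively with KHCO3 in MeOH at 0 °C, which leaves the acetates in place.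

## Further compounds

F1 | step 3 | 2-{(2E)-4-[(tert-butyldimethylsilyl)oxy]-1-[dimethyl(propan-2-yloxy)silyl]-3-iodobut-2-en-2-yl}-4-methylcyclohex-3-ene-1,2-diol | CC1=CC(O)(/C(C[Si](C)(C)OC(C)C)=C(\I)CO[Si](C)(C)C(C)(C)C)C(O)CC1
F2 | step 8 | (4Z,8S)-6-acetoxy-13-[(tert-butyldimethylsilyl)oxy]-1-oxo-8-[(triethylsilyl)oxy]germacra-4,7(11),10(14)-trien-6,12-olide (C6 epimers) | C=C1C[C@H](O[Si](CC)(CC)CC)C2=C(CO[Si](C)(C)C(C)(C)C)C(=O)OC2(OC(C)=O)/C=C(/C)CCC1=O
F3 | step 10 | (1R,4Z,6R,8S)-8,13-diacetoxy-1-hydroxygermacra-4,7(11),10(14)-trien-6,12-olide | C=C1C[C@H](OC(C)=O)C2=C(COC(C)=O)C(=O)O[C@@H]2/C=C(/C)CC[C@H]1O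
F4 | step 10 | (1S,4Z,6R,8S)-8,13-diacetoxy-1-(formyloxy)germacra-4,7(11),10(14)-trien-6,12-olide | C=C1C[C@H](OC(C)=O)C2=C(COC(C)=O)C(=O)O[C@@H]2/C=C(/C)CC[C@@H]1OC=O
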